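Atoms are numbered as in labdanes: ring A = C1–C5 and C10, ring B = C5–C10, C17 = formyl carbon on C8, C20 = methyl on C10.
Retrosynthesis: C15/C16 of the side chain (ynoate + Me2CuLi) → both ring bonds C4–C5 and C9–C10 (one radical bicyclization of a polyene) → C1–C2 and C3–C4 (three-component union around a two-carbon linchpin) → C8=C9 (olefination).
Enabling feature: in ring A the carbinol C3 lies between the CH2 C2 and the fully substituted C4, so C2–C3 is an acetyl unit whose α-carbon can take the allylic C1 and whose carbonyl carbon can take an isopropenyl C4; the 3-hydroxy-4,4-dimethyl pattern is then the hydrogen-atom adduct of an isopropenyl carbinol.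
Forward: chain joined at C8=C9 (step 3), C1 activated (steps 4, 5), C1–C2 and C3–C4 formed (step 6), ring A then ring B closed in one cascade (step 8), side chain and C17 adjusted (steps 9–13).
Stereochemistry: C3 by catalytic oxazaborolidine reduction (step 7); C5, C10 and C9 relayed from C3 in the chair–chair bicyclization; C8 by equilibration; 13Z by syn-carbocupration; the alkene geometries from steps 3 and 4 programme the trans ring fusion and the equatorial C9 chain.

Key step: step 6

Remark: step 8 leaves C8 unset, so 14 is carried as a C8-epimer mixture that step 9 equilibrates to the single diequatorial isomer.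

Step 1
Reactants: 1 methyl 2-[bis(2,2,2-trifluoroethoxy)phosphoryl]acetate; 2 5-bromo-2-methylpent-2-ene
Product: 3 methyl 2-[bis(2,2,2-trifluoroethoxy)phosphoryl]-6-methylhept-5-enoate (racemic)
Conditions: NaH, DMF, 0 °C; then 2, NaI (cat.), 60 °C
Reagents that add atoms: none
Why: C-alkylation of the sodium salt of a doubly stabilized phosphonoacetate with a primary bromide (SN2, iodide catalysis) is the standard entry to α-substituted Still–Gennari reagents, and the stereocenter formed is racemic and becomes sp2 in step 3.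

Step 2
Reactants: 4 5-(trimethylsilyl)pent-4-yn-1-ol
Product: 5 5-(trimethylsilyl)pent-4-ynal
Conditions: TEMPO (2,2,6,6-tetramethylpiperidin-1-oxyl, cat.), PhI(OAc)2, CH2Cl2, rt
Reagents that add atoms: none
Why: Nitroxyl-catalysed oxidation with PhI(OAc)2 as terminal oxidant stops at the aldehyde and leaves the silyl alkyne untouched; no stereocenter is involved.

Step 3
Reactants: 3 methyl 2-[bis(2,2,2-trifluoroethoxy)phosphoryl]-6-methylhept-5-enoate; 5 5-(trimethylsilyl)pent-4-ynal
Product: 6 methyl (2Z)-2-(4-methylpent-3-en-1-yl)-7-(trimethylsilyl)hept-2-en-6-ynoate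
Conditions: 3, KN(SiMe3)2, 18-crown-6, THF, −78 °C; then 5
Reagents that add atoms: none
Why: Still–Gennari modification of the Horner–Wadsworth–Emmons olefination, in which the electron-poor bis(trifluoroethyl) phosphonate and the crown-ether-separated potassium ion make elimination from the kinetic adduct fast, so that the ester ends cis to the new chain (2Z), the geometry that later places the C11 chain equatorial on ring B.

Step 4
Reactants: 6 methyl (2Z)-2-(4-methylpent-3-en-1-yl)-7-(trimethylsilyl)hept-2-en-6-ynoate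
Product: 7 methyl (2Z)-2-[(3E)-5-hydroxy-4-methylpent-3-en-1-yl]-7-(trimethylsilyl)hept-2-en-6-ynoate
Conditions: SeO2 (cat.), t-BuOOH, CH2Cl2, 0 °C to rt
Reagents that add atoms: tert-butyl hydroperoxide, CC(C)(C)OO
Why: SeO2 allylic oxidation (ene reaction, then [2,3]-sigmatropic shift) should touch only the electron-rich trisubstituted alkene and, with its usual selectivity, the methyl group trans to the chain, which gives the (E)-allylic alcohol needed for a trans ring fusion and spares the electron-poor enoate.

Step 5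
Reactants: 7 methyl (2Z)-2-[(3E)-5-hydroxy-4-methylpent-3-en-1-yl]-7-(trimethylsilyl)hept-2-en-6-ynoate
Product: 8 methyl (2Z)-2-[(3E)-5-bromo-4-methylpent-3-en-1-yl]-7-(trimethylsilyl)hept-2-en-6-ynoate
Conditions: CBr4, PPh3, CH2Cl2, 0 °C
Reagents that add atoms: tetrabromomethane, BrC(Br)(Br)Br
Why: Appel bromination converts the primary allylic alcohol into the bromide under neutral conditions by SN2 displacement of the oxyphosphonium group, without allylic transposition or loss of the (3E) geometry.

Step 6
Reactants: 8 methyl (2Z)-2-[(3E)-5-bromo-4-methylpent-3-en-1-yl]-7-(trimethylsilyl)hept-2-en-6-ynoate; 9 N-methoxy-N-methylacetamide; 10 prop-1-en-2-ylmagnesium bromide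
Product: 12 methyl (2Z)-2-[(3E)-4,8-dimethyl-7-oxonona-3,8-dien-1-yl]-7-(trimethylsilyl)hept-2-en-6-ynoate, via alkylated Weinreb amide 11 (not isolated)
Conditions: 9, LiN(i-Pr)2, THF, −78 °C; then 8, −78 to −40 °C; then 10, −40 to 0 °C; cold aq. HCl
Reagents that add atoms: none
Why: The lithium enolate of the acetamide (its α-carbon becomes C2) displaces the primary allylic bromide of 8 in an SN2 alkylation (bond C1–C2), and the Weinreb amide 11 so formed then accepts the isopropenyl Grignard reagent at its carbonyl carbon (C3) to give a chelated tetrahedral adduct that collapses to the ketone only on acidic work-up (bond C3–C4), so the acetyl unit serves as a two-carbon linchpin between an electrophile and a nucleophile in one flask. The closest known reaction types are the α-alkylation of amide enolates with allylic halides and the Weinreb ketone synthesis. No ring is closed and no stereocenter is set here; the step delivers the isopropenyl ketone from which C3 is set by catalysis in step 7 and from which the C4 radical for both ring closures is generated in step 8. The step needs SN2 rather than SN2' attack, which the unhindered primary bromide on a trisubstituted alkene secures with retention of the (3E) geometry, and it needs the organomagnesium reagent to choose the amide over the methyl ester, which chelation by the N-methoxy group and the hindered, conjugated, α-branched ester should secure at low temperature. Adding the bromide to the preformed enolate at −78 °C keeps proton transfer from the γ-positions of the enoate slow relative to alkylation, and the cold acidic quench keeps the liberated hydroxylamine from adding to the enone.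

Step 7
Reactants: 12 methyl (2Z)-2-[(3E)-4,8-dimethyl-7-oxonona-3,8-dien-1-yl]-7-(trimethylsilyl)hept-2-en-6-ynoate
Product: 13 methyl (2Z)-2-[(3E,7R)-7-hydroxy-4,8-dimethylnona-3,8-dien-1-yl]-7-(trimethylsilyl)hept-2-en-6-ynoate
Conditions: (S)-1-methyl-3,3-diphenyltetrahydro-1H,3H-pyrrolo[1,2-c][1,3,2]oxazaborole (cat.), catecholborane, toluene, −78 °C; aqueous work-up
Reagents that add atoms: none
Why: Corey–Bakshi–Shibata reduction, in which the (S)-oxazaborolidine binds the ketone with the α-branched sp2 isopropenyl group as the large substituent and delivers hydride from coordinated catecholborane to one face, should set C3 as (R) under catalyst control, while the ester, the alkenes and the alkyne do not react with catecholborane at −78 °C.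

Step 8
Reactants: 13 methyl (2Z)-2-[(3E,7R)-7-hydroxy-4,8-dimethylnona-3,8-dien-1-yl]-7-(trimethylsilyl)hept-2-en-6-ynoate
Product: 14 methyl (1R,4aS,6R,8aS)-6-hydroxy-5,5,8a-trimethyl-1-[4-(trimethylsilyl)but-3-yn-1-yl]decahydronaphthalene-2-carboxylate (mixture of epimers at C-2 of the decalin, which is C8)
Conditions: Fe(acac)3 (cat.), PhSiH3, EtOH/ethylene glycol, 60 °C
Reagents that add atoms: none
Why: Metal-hydride hydrogen-atom-transfer-initiated radical polyene cyclization with Giese termination: the iron hydride should deliver H to the CH2 of the 1,1-disubstituted alkene (creating the second methyl on C4), the tertiary C4 radical should close ring A 6-endo on C5 and the resulting C10 radical ring B 6-endo on the β-carbon C9 of the acrylate, through a chair–chair arrangement with the C3 hydroxyl and the C6 and C11 chains equatorial, so that C5, C10 and C9 are relayed from C3 with a trans ring fusion (as in the related epoxypolyene radical cyclizations), and the α-ester radical at C8 is reduced and protonated without control.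

Step 9
Reactants: 14 methyl (1R,4aS,6R,8aS)-6-hydroxy-5,5,8a-trimethyl-1-[4-(trimethylsilyl)but-3-yn-1-yl]decahydronaphthalene-2-carboxylate
Product: 15 methyl (1R,2S,4aS,6R,8aS)-1-(but-3-yn-1-yl)-6-hydroxy-5,5,8a-trimethyldecahydronaphthalene-2-carboxylate
Conditions: NaOMe (cat.), MeOH, 50 °C
Reagents that add atoms: none
Why: Methoxide should equilibrate the enolizable ester-bearing C8 to the diequatorial (2S) isomer trans to the C9 chain (thermodynamic control) and in the same operation cleave the C(sp)–Si bond and any O–Si bond formed by the silane in step 8.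

Step 10
Reactants: 15 methyl (1R,2S,4aS,6R,8aS)-1-(but-3-yn-1-yl)-6-hydroxy-5,5,8a-trimethyldecahydronaphthalene-2-carboxylate
Product: 16 [(1R,2S,4aS,6R,8aS)-1-(but-3-yn-1-yl)-6-hydroxy-5,5,8a-trimethyldecahydronaphthalen-2-yl]methanol
Conditions: LiAlH4, THF, 0 °C to rt
Reagents that add atoms: none
Why: LiAlH4 reduction of the ester to the primary alcohol takes C17 out of the ester oxidation level before the side-chain ester is built, and neither the terminal alkyne nor any stereocenter is affected.

Step 11
Reactants: 16 [(1R,2S,4aS,6R,8aS)-1-(but-3-yn-1-yl)-6-hydroxy-5,5,8a-trimethyldecahydronaphthalen-2-yl]methanol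
Product: 17 methyl 5-[(1R,2S,4aS,6R,8aS)-6-hydroxy-2-(hydroxymethyl)-5,5,8a-trimethyldecahydronaphthalen-1-yl]pent-2-ynoate
Conditions: PdCl2 (cat.), CuCl2, NaOAc, CO (1 atm), MeOH, rt
Reagents that add atoms: carbon monoxide, [C-]#[O+]; methanol, CO
Why: Palladium-catalysed oxidative methoxycarbonylation of a terminal alkyne (alkynylpalladium, CO insertion, methanolysis, CuCl2 as reoxidant) gives the alk-2-ynoate under non-basic conditions that tolerate the free diol.

Step 12
Reactants: 17 methyl 5-[(1R,2S,4aS,6R,8aS)-6-hydroxy-2-(hydroxymethyl)-5,5,8a-trimethyldecahydronaphthalen-1-yl]pent-2-ynoate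
Product: 18 methyl (2Z)-5-[(1R,2S,4aS,6R,8aS)-6-hydroxy-2-(hydroxymethyl)-5,5,8a-trimethyldecahydronaphthalen-1-yl]-3-methylpent-2-enoate
Conditions: Me2CuLi (excess), THF, −78 °C; MeOH, then aq. NH4Cl, −78 °C
Reagents that add atoms: lithium dimethylcuprate, [Li+].C[Cu-]C
Why: Conjugate syn-carbocupration of the ynoate by Me2CuLi at −78 °C and protonation of the alkenylcuprate with retention place the new methyl and the new hydrogen cis, which gives the (2Z)-3-methyl enoate stereospecifically as long as the quench is done cold.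

Step 13
Reactants: 18 methyl (2Z)-5-[(1R,2S,4aS,6R,8aS)-6-hydroxy-2-(hydroxymethyl)-5,5,8a-trimethyldecahydronaphthalen-1-yl]-3-methylpent-2-enoate
Product: 19 methyl (2Z)-5-[(1R,2S,4aS,6R,8aS)-2-formyl-6-hydroxy-5,5,8a-trimethyldecahydronaphthalen-1-yl]-3-methylpent-2-enoate (CNP0188570.1)
Conditions: TEMPO (2,2,6,6-tetramethylpiperidin-1-oxyl, cat.), PhI(OAc)2, CH2Cl2, rt
Reagents that add atoms: none
Why: TEMPO/PhI(OAc)2 oxidation is selective for the primary alcohol over the hindered secondary C3 hydroxyl and stops at the aldehyde, and the equatorial C8 configuration set in step 9 is the thermodynamic one and is kept under these non-basic conditions.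

Compound list
1 | methyl 2-[bis(2,2,2-trifluoroethoxy)phosphoryl]acetate | COC(=O)CP(=O)(OCC(F)(F)F)OCC(F)(F)F | starting material
2 | 5-bromo-2-methylpent-2-ene | CC(C)=CCCBr | starting material
3 | methyl 2-[bis(2,2,2-trifluoroethoxy)phosphoryl]-6-methylhept-5-enoate (racemic) | COC(=O)C(CCC=C(C)C)P(=O)(OCC(F)(F)F)OCC(F)(F)F | intermediate
4 | 5-(trimethylsilyl)pent-4-yn-1-ol | C[Si](C)(C)C#CCCCO | starting material
5 | 5-(trimethylsilyl)pent-4-ynal | C[Si](C)(C)C#CCCC=O | intermediate
6 | methyl (2Z)-2-(4-methylpent-3-en-1-yl)-7-(trimethylsilyl)hept-2-en-6-ynoate | COC(=O)/C(CCC=C(C)C)=C\CCC#C[Si](C)(C)C | intermediate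
7 | methyl (2Z)-2-[(3E)-5-hydroxy-4-methylpent-3-en-1-yl]-7-(trimethylsilyl)hept-2-en-6-ynoate | COC(=O)/C(CC/C=C(\C)CO)=C\CCC#C[Si](C)(C)C | intermediate
8 | methyl (2Z)-2-[(3E)-5-bromo-4-methylpent-3-en-1-yl]-7-(trimethylsilyl)hept-2-en-6-ynoate | COC(=O)/C(CC/C=C(\C)CBr)=C\CCC#C[Si](C)(C)C | intermediate
9 | N-methoxy-N-methylacetamide | CC(=O)N(C)OC | starting material
10 | prop-1-en-2-ylmagnesium bromide | C=C(C)[Mg]Br | starting material
11 | methyl (2Z)-2-[(3E)-7-[methoxy(methyl)amino]-4-methyl-7-oxohept-3-en-1-yl]-7-(trimethylsilyl)hept-2-en-6-ynoate (not isolated) | CON(C)C(=O)CC/C(C)=C/CC/C(C(=O)OC)=C/CCC#C[Si](C)(C)C | intermediate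
12 | methyl (2Z)-2-[(3E)-4,8-dimethyl-7-oxonona-3,8-dien-1-yl]-7-(trimethylsilyl)hept-2-en-6-ynoate | C=C(C)C(=O)CC/C(C)=C/CC/C(C(=O)OC)=C/CCC#C[Si](C)(C)C | intermediate
13 | methyl (2Z)-2-[(3E,7R)-7-hydroxy-4,8-dimethylnona-3,8-dien-1-yl]-7-(trimethylsilyl)hept-2-en-6-ynoate | C=C(C)[C@H](O)CC/C(C)=C/CC/C(C(=O)OC)=C/CCC#C[Si](C)(C)C | intermediate
14 | methyl (1R,4aS,6R,8aS)-6-hydroxy-5,5,8a-trimethyl-1-[4-(trimethylsilyl)but-3-yn-1-yl]decahydronaphthalene-2-carboxylate (epimer mixture at C-2) | C[Si](C)(C)C#CCC[C@@H]1C(C(=O)OC)CC[C@@H]2C(C)(C)[C@H](O)CC[C@@]12C | intermediate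
15 | methyl (1R,2S,4aS,6R,8aS)-1-(but-3-yn-1-yl)-6-hydroxy-5,5,8a-trimethyldecahydronaphthalene-2-carboxylate | C#CCC[C@@H]1[C@@H](C(=O)OC)CC[C@@H]2C(C)(C)[C@H](O)CC[C@@]12C | intermediate
16 | [(1R,2S,4aS,6R,8aS)-1-(but-3-yn-1-yl)-6-hydroxy-5,5,8a-trimethyldecahydronaphthalen-2-yl]methanol | C#CCC[C@@H]1[C@@H](CO)CC[C@@H]2C(C)(C)[C@H](O)CC[C@@]12C | intermediate
17 | methyl 5-[(1R,2S,4aS,6R,8aS)-6-hydroxy-2-(hydroxymethyl)-5,5,8a-trimethyldecahydronaphthalen-1-yl]pent-2-ynoate | COC(=O)C#CCC[C@@H]1[C@@H](CO)CC[C@@H]2C(C)(C)[C@H](O)CC[C@@]12C | intermediate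
18 | methyl (2Z)-5-[(1R,2S,4aS,6R,8aS)-6-hydroxy-2-(hydroxymethyl)-5,5,8a-trimethyldecahydronaphthalen-1-yl]-3-methylpent-2-enoate | COC(=O)/C=C(/C)CC[C@@H]1[C@@H](CO)CC[C@@H]2C(C)(C)[C@H](O)CC[C@@]12C | intermediate
19 | methyl (2Z)-5-[(1R,2S,4aS,6R,8aS)-2-formyl-6-hydroxy-5,5,8a-trimethyldecahydronaphthalen-1-yl]-3-methylpent-2-enoate | COC(=O)/C=C(/C)CC[C@@H]1[C@@H](C=O)CC[C@@H]2C(C)(C)[C@H](O)CC[C@@]12C | target

Total step count: 13. Longest linear sequence: 12 steps (steps 1 and 3–13).

Steps most likely to fail

Step 8. The first tertiary radical may be reduced under the reducing conditions before ring A closes, the hydrogen atom may be delivered to the trisubstituted alkene instead of the isopropenyl group, or facial control in the first ring closure may be poor. The fallback sets out from 12 and comes back at 14; it generates the same C4 radical by reductive opening of an oxirane with trivalent titanium instead of by hydrogen-atom transfer. Ketone 12 is reduced with the (R)-enantiomer of the oxazaborolidine of step 7 and catecholborane to methyl (2Z)-2-[(3E,7S)-7-hydroxy-4,8-dimethylnona-3,8-dien-1-yl]-7-(trimethylsilyl)hept-2-en-6-ynoate F1. Mukaiyama hydration of its 1,1-disubstituted alkene (Co(acac)2, PhSiH3, O2, i-PrOH) gives methyl (2Z)-2-[(3E,7S)-7,8-dihydroxy-4,8-dimethylnon-3-en-1-yl]-7-(trimethylsilyl)hept-2-en-6-ynoate F2. MsCl/Et3N sulfonylates only the secondary hydroxyl to give methyl (2Z)-2-[(3E,7S)-8-hydroxy-7-(methanesulfonyloxy)-4,8-dimethylnon-3-en-1-yl]-7-(trimethylsilyl)hept-2-en-6-ynoate F3, and NaH in THF closes the oxirane with inversion at C3 to give methyl (2Z)-2-[(3E)-6-[(2R)-3,3-dimethyloxiran-2-yl]-4-methylhex-3-en-1-yl]-7-(trimethylsilyl)hept-2-en-6-ynoate F4. (C5H5)2TiCl (from (C5H5)2TiCl2 and Mn, THF) should open the oxirane at C4 (Nugent–RajanBabu opening); the tertiary radical should then run through the same 6-endo/6-endo sequence, with the α-ester radical reduced to a titanium enolate and protonated on work-up, to give 14.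

Step 6. The strongly basic amide enolate may take a proton from the γ-positions of the enoate or condense with itself, and the organomagnesium reagent may add to the methyl ester. The fallback sets out from 8 and comes back at 12; it makes the two bonds in two separate, non-basic, ester-tolerant palladium-catalysed couplings. The Reformatsky reagent from S-ethyl 2-bromoethanethioate and Zn is allylated with 8 under Pd(PPh3)4 catalysis to give methyl (2Z)-2-[(3E)-7-(ethylsulfanyl)-4-methyl-7-oxohept-3-en-1-yl]-7-(trimethylsilyl)hept-2-en-6-ynoate F5, and Fukuyama coupling of this thioester with prop-1-en-2-ylzinc bromide (PdCl2(PPh3)2 cat., THF) gives 12.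

Step 7. Facial discrimination between the isopropenyl group and the primary alkyl chain may be insufficient, which would lower the enantiomeric purity that every later stereocenter inherits. The fallback sets out from 12 and comes back at 13; it replaces asymmetric reduction by racemic reduction and kinetic resolution. Luche reduction (NaBH4, CeCl3·7H2O, MeOH) gives racemic methyl (2Z)-2-[(3E)-7-hydroxy-4,8-dimethylnona-3,8-dien-1-yl]-7-(trimethylsilyl)hept-2-en-6-ynoate F6. Sharpless kinetic resolution (Ti(OiPr)4, L-(+)-diisopropyl tartrate, t-BuOOH, 4 Å molecular sieves, CH2Cl2, −20 °C) should epoxidize the (7S)-enantiomer to methyl (2Z)-2-[(3E,7S)-7-hydroxy-4-methyl-7-(2-methyloxiran-2-yl)hept-3-en-1-yl]-7-(trimethylsilyl)hept-2-en-6-ynoate F7 (oxirane carbon not assigned) and leave the (7R)-alcohol 13.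

Further compounds
F1 | step 8 | methyl (2Z)-2-[(3E,7S)-7-hydroxy-4,8-dimethylnona-3,8-dien-1-yl]-7-(trimethylsilyl)hept-2-en-6-ynoate | C=C(C)[C@@H](O)CC/C(C)=C/CC/C(C(=O)OC)=C/CCC#C[Si](C)(C)C
F2 | step 8 | methyl (2Z)-2-[(3E,7S)-7,8-dihydroxy-4,8-dimethylnon-3-en-1-yl]-7-(trimethylsilyl)hept-2-en-6-ynoate | CC(C)(O)[C@@H](O)CC/C(C)=C/CC/C(C(=O)OC)=C/CCC#C[Si](C)(C)C
F3 | step 8 | methyl (2Z)-2-[(3E,7S)-8-hydroxy-7-(methanesulfonyloxy)-4,8-dimethylnon-3-en-1-yl]-7-(trimethylsilyl)hept-2-en-6-ynoate | CC(C)(O)[C@@H](OS(C)(=O)=O)CC/C(C)=C/CC/C(C(=O)OC)=C/CCC#C[Si](C)(C)C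
F4 | step 8 | methyl (2Z)-2-[(3E)-6-[(2R)-3,3-dimethyloxiran-2-yl]-4-methylhex-3-en-1-yl]-7-(trimethylsilyl)hept-2-en-6-ynoate | CC1(C)[C@H](O1)CC/C(C)=C/CC/C(C(=O)OC)=C/CCC#C[Si](C)(C)C
F5 | step 6 | methyl (2Z)-2-[(3E)-7-(ethylsulfanyl)-4-methyl-7-oxohept-3-en-1-yl]-7-(trimethylsilyl)hept-2-en-6-ynoate | CCSC(=O)CC/C(C)=C/CC/C(C(=O)OC)=C/CCC#C[Si](C)(C)C
F6 | step 7 | methyl (2Z)-2-[(3E)-7-hydroxy-4,8-dimethylnona-3,8-dien-1-yl]-7-(trimethylsilyl)hept-2-en-6-ynoate (racemic) | C=C(C)C(O)CC/C(C)=C/CC/C(C(=O)OC)=C/CCC#C[Si](C)(C)C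
F7 | step 7 | methyl (2Z)-2-[(3E,7S)-7-hydroxy-4-methyl-7-(2-methyloxiran-2-yl)hept-3-en-1-yl]-7-(trimethylsilyl)hept-2-en-6-ynoate | CC1(CO1)[C@@H](O)CC/C(C)=C/CC/C(C(=O)OC)=C/CCC#C[Si](C)(C)C
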